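The chroman is cut at C2–C3 and at O1–C8a. The fully substituted carbon C2, which carries O1, the methyl group and the C41 octaene chain, is read as the carbonyl carbon of a C43 methyl ketone excised from all-E solanesol; C3, C4 and the benzene ring (C4a to C8a) arrive as a 2-(2-bromoaryl)ethyl Grignard reagent. In one flask the Grignard carbon adds to the ketone under a chiral aminophenolate ligand, which sets C2, and the tertiary alkoxide so formed is arylated at C8a under palladium catalysis, closing the pyran ring. The step exploits the latent ketone at C2 and the 1,4-relation of C3 and C8a across C4–C4a.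

Key step: step 9

Remark: the target has the natural 2R configuration and solanesol is taken as the commercial all-E C45 alcohol, so the seven E double bonds of the side chain are never made or moved; the (1R,2R)-aminophenol ligand of step 9 is assumed to direct the Grignard carbon to the Si face of ketone 3, and if a model addition to geranylacetone shows the opposite sense, its (1S,2S)-antipode is used instead.

Step 1
Reactants: 1 solanesol
Product: 2 (±)-trans-2,3-epoxysolanesol
Conditions: VO(acac)2 (2 mol%), t-BuOOH (1.3 equiv, decane), toluene, 0 °C to rt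
Reagents that add atoms: tert-butyl hydroperoxide, CC(C)(C)OO
Why: hydroxyl-directed vanadium-catalysed epoxidation of an allylic alcohol should touch only the C2=C3 double bond and leave the eight remote trisubstituted olefins alone, and the two racemic stereocentres it creates are destroyed in step 2.

Step 2
Reactants: 2 (±)-trans-2,3-epoxysolanesol
Product: 3 (5E,9E,13E,17E,21E,25E,29E)-6,10,14,18,22,26,30,34-octamethylpentatriaconta-5,9,13,17,21,25,29,33-octaen-2-one
Conditions: H5IO6 (2.5 equiv), THF/H2O 4:1, 0 °C to rt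
Reagents that add atoms: water, O
Why: acid-catalysed hydrolysis of the trisubstituted epoxide to the 1,2,3-triol followed by twofold Malaprade glycol cleavage should excise C1 and C2 and leave C3 as the methyl ketone, isolated olefins being inert to periodate.

Step 3
Reactants: 4 2,3-dimethylphenol
Product: 5 (2,3-dimethylphenoxy)triisopropylsilane
Conditions: i-Pr3SiCl, imidazole, DMF, rt
Reagents that add atoms: triisopropylsilyl chloride, CC(C)[Si](Cl)(C(C)C)C(C)C
Why: standard silylation of a phenol gives a bulky silyl ether that should survive organometallic and basic steps and shield the ortho position.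

Step 4
Reactants: 5 (2,3-dimethylphenoxy)triisopropylsilane
Product: 6 2-[3,4-dimethyl-5-(triisopropylsilyloxy)phenyl]-4,4,5,5-tetramethyl-1,3,2-dioxaborolane
Conditions: B2pin2 (1.0 equiv), [Ir(OMe)(cod)]2 (1.5 mol%), 4,4'-di-tert-butyl-2,2'-bipyridine (3 mol%), THF, 80 °C
Reagents that add atoms: bis(pinacolato)diboron, CC1(C)OB(OC1(C)C)B1OC(C)(C)C(C)(C)O1
Why: sterically governed iridium-catalysed C–H borylation should go to the only ring C–H without an ortho substituent, the future C4a.

Step 5
Reactants: 6 2-[3,4-dimethyl-5-(triisopropylsilyloxy)phenyl]-4,4,5,5-tetramethyl-1,3,2-dioxaborolane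
Product: 7 (5-ethenyl-2,3-dimethylphenoxy)triisopropylsilane
Conditions: vinyl bromide (1 M in THF, 2 equiv), Pd(dppf)Cl2 (3 mol%), K3PO4 (3 equiv), THF/H2O, 60 °C
Reagents that add atoms: vinyl bromide, C=CBr
Why: Suzuki–Miyaura coupling of an unhindered aryl boronic ester with a vinyl halide is routine and installs the two carbons that become C4 and C3.

Step 6
Reactants: 7 (5-ethenyl-2,3-dimethylphenoxy)triisopropylsilane
Product: 8 2-[3,4-dimethyl-5-(triisopropylsilyloxy)phenyl]ethanol
Conditions: 9-BBN (1.3 equiv), THF, 0 °C to rt; then NaBO3·4H2O, THF/H2O, rt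
Reagents that add atoms: sodium perborate, [Na+].[Na+].O[B-]1(O)OO[B-](O)(O)OO1
Why: anti-Markovnikov hydroboration of a styrene with 9-BBN and mild perborate oxidation should give the primary alcohol without cleaving the aryl silyl ether.

Step 7
Reactants: 8 2-[3,4-dimethyl-5-(triisopropylsilyloxy)phenyl]ethanol
Product: 9 2-[2-bromo-3,4-dimethyl-5-(triisopropylsilyloxy)phenyl]ethanol
Conditions: NBS (1.05 equiv), MeCN, 0 °C
Reagents that add atoms: N-bromosuccinimide, O=C1CCC(=O)N1Br
Why: electrophilic aromatic bromination should occur para to the silyloxy group (the future C8a), because the only other free position lies between the bulky silyloxy group and the side chain.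

Step 8
Reactants: 9 2-[2-bromo-3,4-dimethyl-5-(triisopropylsilyloxy)phenyl]ethanol
Product: 10 [4-bromo-5-(2-bromoethyl)-2,3-dimethylphenoxy]triisopropylsilane
Conditions: CBr4, PPh3, CH2Cl2, 0 °C
Reagents that add atoms: carbon tetrabromide, BrC(Br)(Br)Br
Why: the Appel reaction converts the primary alcohol into the primary bromide under neutral conditions that leave the aryl bromide and the silyl ether alone.

Step 9
Reactants: 3 (5E,9E,13E,17E,21E,25E,29E)-6,10,14,18,22,26,30,34-octamethylpentatriaconta-5,9,13,17,21,25,29,33-octaen-2-one; 10 [4-bromo-5-(2-bromoethyl)-2,3-dimethylphenoxy]triisopropylsilane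
Product: 13 O-triisopropylsilyl plastochromanol-8, via Grignard reagent 11 (not isolated), via bromomagnesium tertiary alkoxide 12 (not isolated)
Conditions: 10 (2.3 equiv), Mg, Et2O, rt; 2,4-di-tert-butyl-6-({[(1R,2R)-2-(dimethylamino)cyclohexyl](methyl)amino}methyl)phenol (1.1 equiv), toluene, −80 °C, then 3; then t-BuOH, NaOt-Bu, Pd(OAc)2 (5 mol%), 2-(di-tert-butylphosphino)-1,1'-binaphthyl (7 mol%), 80 °C
Reagents that add atoms: none
Why: Proposed new method: magnesium inserts chemoselectively into the primary C–Br bond of 10, the resulting Grignard reagent 11 adds through a chelated chiral aminophenolate–magnesium complex to the Si face of methyl ketone 3 to make the C2–C3 bond, and the tertiary alkoxide 12 is then arylated at C8a in the same flask by oxidative addition of the aryl bromide to zerovalent palladium, alkoxide transfer and C–O reductive elimination. The closest known reaction types are the chiral-ligand-mediated asymmetric Grignard addition to aryl alkyl ketones (not yet shown for a methyl ketone whose other substituent is a primary alkyl chain, nor run in tandem with an etherification) and the palladium-catalysed intramolecular etherification of aryl bromides with tertiary alcohols. The dihydropyran ring closes by intramolecular O-arylation through a seven-membered arylpalladium alkoxide that has no β-hydrogen on the carbinol carbon. The single stereocentre C2 is set in the addition by the chiral ligand (R from Si-face attack, the sense assumed for the (1R,2R)-ligand in the remark above) and is not touched afterwards. The step needs 1,2-addition to outrun enolisation of the methyl ketone, which low temperature and the non-polar medium should favour, and needs the catalyst to ignore the eight trisubstituted olefins, which are poor partners for arylpalladium species.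

Step 10
Reactants: 13 O-triisopropylsilyl plastochromanol-8
Product: 14 plastochromanol-8
Conditions: n-Bu4NF (1.1 equiv), THF, 0 °C, argon; then H2O
Reagents that add atoms: none
Why: fluoride cleavage of the aryl silyl ether should free the phenol without affecting the polyene or the C2 stereocentre, air being excluded to protect the electron-rich chromanol.

Compound list
1 | solanesol, (2E,6E,10E,14E,18E,22E,26E,30E)-3,7,11,15,19,23,27,31,35-nonamethylhexatriaconta-2,6,10,14,18,22,26,30,34-nonaen-1-ol | CC(C)=CCC/C(C)=C/CC/C(C)=C/CC/C(C)=C/CC/C(C)=C/CC/C(C)=C/CC/C(C)=C/CC/C(C)=C/CC/C(C)=C/CO | starting material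
2 | (±)-trans-2,3-epoxysolanesol (racemate, 2R,3R enantiomer drawn) | CC(C)=CCC/C(C)=C/CC/C(C)=C/CC/C(C)=C/CC/C(C)=C/CC/C(C)=C/CC/C(C)=C/CC/C(C)=C/CC[C@@]1(C)O[C@@H]1CO | intermediate
3 | (5E,9E,13E,17E,21E,25E,29E)-6,10,14,18,22,26,30,34-octamethylpentatriaconta-5,9,13,17,21,25,29,33-octaen-2-one | CC(C)=CCC/C(C)=C/CC/C(C)=C/CC/C(C)=C/CC/C(C)=C/CC/C(C)=C/CC/C(C)=C/CC/C(C)=C/CCC(C)=O | intermediate
4 | 2,3-dimethylphenol | Cc1cccc(O)c1C | starting material
5 | (2,3-dimethylphenoxy)triisopropylsilane | Cc1cccc(O[Si](C(C)C)(C(C)C)C(C)C)c1C | intermediate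
6 | 2-[3,4-dimethyl-5-(triisopropylsilyloxy)phenyl]-4,4,5,5-tetramethyl-1,3,2-dioxaborolane | Cc1cc(B2OC(C)(C)C(C)(C)O2)cc(O[Si](C(C)C)(C(C)C)C(C)C)c1C | intermediate
7 | (5-ethenyl-2,3-dimethylphenoxy)triisopropylsilane | C=Cc1cc(C)c(C)c(O[Si](C(C)C)(C(C)C)C(C)C)c1 | intermediate
8 | 2-[3,4-dimethyl-5-(triisopropylsilyloxy)phenyl]ethanol | OCCc1cc(C)c(C)c(O[Si](C(C)C)(C(C)C)C(C)C)c1 | intermediate
9 | 2-[2-bromo-3,4-dimethyl-5-(triisopropylsilyloxy)phenyl]ethanol | OCCc1cc(O[Si](C(C)C)(C(C)C)C(C)C)c(C)c(C)c1Br | intermediate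
10 | [4-bromo-5-(2-bromoethyl)-2,3-dimethylphenoxy]triisopropylsilane | BrCCc1cc(O[Si](C(C)C)(C(C)C)C(C)C)c(C)c(C)c1Br | intermediate
11 | {2-[2-bromo-3,4-dimethyl-5-(triisopropylsilyloxy)phenyl]ethyl}magnesium bromide, Grignard reagent formed in the flask | Br[Mg]CCc1cc(O[Si](C(C)C)(C(C)C)C(C)C)c(C)c(C)c1Br | intermediate
12 | bromomagnesium (R)-alkoxide of the tertiary alcohol from 3 and 11, formed in the flask | CC(C)=CCC/C(C)=C/CC/C(C)=C/CC/C(C)=C/CC/C(C)=C/CC/C(C)=C/CC/C(C)=C/CC/C(C)=C/CC[C@@](C)(O[Mg]Br)CCc1cc(O[Si](C(C)C)(C(C)C)C(C)C)c(C)c(C)c1Br | intermediate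
13 | O-triisopropylsilyl plastochromanol-8, triisopropyl{[(2R)-2,7,8-trimethyl-2-[(3E,7E,11E,15E,19E,23E,27E)-4,8,12,16,20,24,28,32-octamethyltritriaconta-3,7,11,15,19,23,27,31-octaen-1-yl]-3,4-dihydro-2H-chromen-6-yl]oxy}silane | CC(C)=CCC/C(C)=C/CC/C(C)=C/CC/C(C)=C/CC/C(C)=C/CC/C(C)=C/CC/C(C)=C/CC/C(C)=C/CC[C@]1(C)CCc2cc(O[Si](C(C)C)(C(C)C)C(C)C)c(C)c(C)c2O1 | intermediate
14 | plastochromanol-8, (2R)-2,7,8-trimethyl-2-[(3E,7E,11E,15E,19E,23E,27E)-4,8,12,16,20,24,28,32-octamethyltritriaconta-3,7,11,15,19,23,27,31-octaen-1-yl]-3,4-dihydro-2H-chromen-6-ol | CC(C)=CCC/C(C)=C/CC/C(C)=C/CC/C(C)=C/CC/C(C)=C/CC/C(C)=C/CC/C(C)=C/CC/C(C)=C/CC[C@]1(C)CCc2cc(O)c(C)c(C)c2O1 | target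

Total step count: 10 (2 steps to ketone 3, 6 steps to dibromide 10, the union in step 9 and the deprotection in step 10).
Longest linear sequence: 8 steps (4 to 14, steps 3 to 10).

Steps most likely to fail

Step 9 (Proposed new method). The ligand may discriminate poorly between the methyl and the CH2CH2 flank of ketone 3 and give low enantiomeric purity. Enolisation of 3 may compete with addition, and magnesium salts or the aminophenolate may slow the palladium-catalysed ring closure. The fallback uses known, stereospecific chemistry and runs from 3 and 10 back to 13. Ketone 3 is reduced (NaBH4, MeOH/THF) to the racemic secondary alcohol F1. Kinetic resolution with Candida antarctica lipase B and vinyl acetate leaves the (S)-alcohol F2 and gives the (R)-acetate F3. Methanolysis of F3 (K2CO3, MeOH) gives the (R)-alcohol F4. Both enantiomers converge on the (R)-2,4,6-triisopropylbenzoate F5: F2 by Mitsunobu esterification with 2,4,6-triisopropylbenzoic acid (PPh3, DIAD), which inverts, and F4 by acylation with 2,4,6-triisopropylbenzoyl chloride (NaH, THF), which retains. F5 is lithiated with retention (s-BuLi, TMEDA, cyclopentyl methyl ether, −60 °C) and trapped with the neopentyl glycol boronic ester F6, made from 11 with B(OMe)3 and then neopentyl glycol. The 1,2-metallate shift, with inversion at carbon, gives the tertiary boronic ester F7. Oxidation (NaOH, H2O2) with retention gives the (R)-tertiary alcohol F8. Pd(OAc)2, 2-(di-tert-butylphosphino)-1,1'-binaphthyl and Cs2CO3 in toluene at 80 °C then close the ring to 13.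

Step 2. The acidic periodate medium may hydrate or cyclise the polyene, or the cleavage may stall at the α-hydroxy aldehyde stage. The fallback runs from 1 to 3 without the epoxide. Solanesol 1 is oxidised with MnO2 in CH2Cl2 to solanesal F9, and a retro-aldol cleavage of this enal (aqueous K2CO3, toluene, n-Bu4NBr, reflux, with acetaldehyde distilled off), as in the citral to methylheptenone conversion, delivers 3.

Step 7. Bromination may go in part to the ring position between the silyloxy group and the side chain, or the HBr formed may cleave the silyl ether. The fallback runs from 8 to 10 and lets the free phenol direct the halogenation. Desilylation of 8 (n-Bu4NF) gives 2-(3-hydroxy-4,5-dimethylphenyl)ethanol F10. Para-selective bromination of the phenol with n-Bu4NBr3 gives 2-(2-bromo-5-hydroxy-3,4-dimethylphenyl)ethanol F11. The Appel reaction (CBr4, PPh3) on the primary alcohol gives 4-bromo-5-(2-bromoethyl)-2,3-dimethylphenol F12, and silylation (i-Pr3SiCl, imidazole) returns to 10.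

Further compounds
F1 | step 9 | racemic (5E,9E,13E,17E,21E,25E,29E)-6,10,14,18,22,26,30,34-octamethylpentatriaconta-5,9,13,17,21,25,29,33-octaen-2-ol | CC(C)=CCC/C(C)=C/CC/C(C)=C/CC/C(C)=C/CC/C(C)=C/CC/C(C)=C/CC/C(C)=C/CC/C(C)=C/CCC(C)O
F2 | step 9 | (S)-secondary alcohol from the lipase resolution | CC(C)=CCC/C(C)=C/CC/C(C)=C/CC/C(C)=C/CC/C(C)=C/CC/C(C)=C/CC/C(C)=C/CC/C(C)=C/CC[C@H](C)O
F3 | step 9 | (R)-acetate from the lipase resolution | CC(C)=CCC/C(C)=C/CC/C(C)=C/CC/C(C)=C/CC/C(C)=C/CC/C(C)=C/CC/C(C)=C/CC/C(C)=C/CC[C@@H](C)OC(C)=O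
F4 | step 9 | (R)-secondary alcohol from methanolysis of the acetate | CC(C)=CCC/C(C)=C/CC/C(C)=C/CC/C(C)=C/CC/C(C)=C/CC/C(C)=C/CC/C(C)=C/CC/C(C)=C/CC[C@@H](C)O
F5 | step 9 | (R)-2,4,6-triisopropylbenzoate of the secondary alcohol | CC(C)=CCC/C(C)=C/CC/C(C)=C/CC/C(C)=C/CC/C(C)=C/CC/C(C)=C/CC/C(C)=C/CC/C(C)=C/CC[C@@H](C)OC(=O)c1c(C(C)C)cc(C(C)C)cc1C(C)C
F6 | step 9 | 2-{2-[2-bromo-3,4-dimethyl-5-(triisopropylsilyloxy)phenyl]ethyl}-5,5-dimethyl-1,3,2-dioxaborinane | CC1(C)COB(CCc2cc(O[Si](C(C)C)(C(C)C)C(C)C)c(C)c(C)c2Br)OC1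
F7 | step 9 | tertiary neopentyl glycol boronic ester from F5 and F6 | CC(C)=CCC/C(C)=C/CC/C(C)=C/CC/C(C)=C/CC/C(C)=C/CC/C(C)=C/CC/C(C)=C/CC/C(C)=C/CC[C@@](C)(B1OCC(C)(C)CO1)CCc1cc(O[Si](C(C)C)(C(C)C)C(C)C)c(C)c(C)c1Br
F8 | step 9 | (R)-tertiary alcohol, open-chain precursor of 13 | CC(C)=CCC/C(C)=C/CC/C(C)=C/CC/C(C)=C/CC/C(C)=C/CC/C(C)=C/CC/C(C)=C/CC/C(C)=C/CC[C@@](C)(O)CCc1cc(O[Si](C(C)C)(C(C)C)C(C)C)c(C)c(C)c1Br
F9 | step 2 | solanesal, (2E,6E,10E,14E,18E,22E,26E,30E)-3,7,11,15,19,23,27,31,35-nonamethylhexatriaconta-2,6,10,14,18,22,26,30,34-nonaenal | CC(C)=CCC/C(C)=C/CC/C(C)=C/CC/C(C)=C/CC/C(C)=C/CC/C(C)=C/CC/C(C)=C/CC/C(C)=C/CC/C(C)=C/C=O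
F10 | step 7 | 2-(3-hydroxy-4,5-dimethylphenyl)ethanol | OCCc1cc(C)c(C)c(O)c1
F11 | step 7 | 2-(2-bromo-5-hydroxy-3,4-dimethylphenyl)ethanol | OCCc1cc(O)c(C)c(C)c1Br
F12 | step 7 | 4-bromo-5-(2-bromoethyl)-2,3-dimethylphenol | BrCCc1cc(O)c(C)c(C)c1Br
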